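**Retrosynthetic overview**

- Feature: ring A (C5–OMe, C6 side chain, C7–H, C8–OH) is a para-methoxyphenol fused at C4a/C8a to an unsubstituted C1(=O)–C2=C3–C4(=O) ene-dione (ring B). It is therefore an aromatised quinone monoketal joined to a four-carbon 1,4-dicarbonyl unit, and the carbon that carries the ketal decides which oxygen stays methylated.
- Key disconnection: C1–C8a and C4–C4a. Ring B, the only ring that is built, is closed last by [4+2] addition of 2,5-bis(trimethylsilyloxy)furan to the C4a=C8a bond of the ring A quinone monoketal; loss of (Me3Si)2O and MeOH in the same operation gives the target with no redox adjustment.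
- The monoketal comes from PhI(OAc)2/MeOH oxidation of the para-methoxyphenol ester, which comes from fluoride desilylation and Steglich esterification at C1'–O.
- C1' (R) is set by Noyori transfer hydrogenation of an aryl ketone; the C6–C1' bond is made by adding the aryllithium from silylated 3-bromo-4-methoxyphenol to the Weinreb amide of 4-methylpent-3-enoic acid.
- The furan is made from succinic anhydride, Me3SiOTf and Et3N. Ring A is bought.

Key step: step 9

Assumption: atom labels follow naphthoquinone numbering (ring B C1–C4, fusion carbons C4a/C8a, ring A C5–C8, side chain C1'–C4'); the furan is not an article of commerce and hydrolyses readily, so it is made fresh and handled under argon.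

**Route**

Step 1
Reactants: 1 3-bromo-4-methoxyphenol
Product: 2 (3-bromo-4-methoxyphenoxy)(tert-butyl)dimethylsilane
Conditions: t-BuMe2SiCl (1.1 equiv), imidazole (2 equiv), DMF, rt
Reagents that add atoms: tert-butyldimethylsilyl chloride, CC(C)(C)[Si](C)(C)Cl
Why: Silylation of the phenol with a silyl chloride and imidazole removes the acidic O–H before the bromine–lithium exchange and keeps the phenol from being acylated in step 5.

Step 2
Reactants: 3 4-methylpent-3-enoic acid
Product: 5 N-methoxy-N,4-dimethylpent-3-enamide, via acyl imidazole 4 (not isolated)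
Conditions: 1,1'-carbonyldiimidazole (1.1 equiv), CH2Cl2, rt; then MeNH(OMe)·HCl (1.2 equiv), rt
Reagents that add atoms: N,O-dimethylhydroxylamine hydrochloride, CNOC.Cl; 1,1'-carbonyldiimidazole, O=C(n1ccnc1)n1ccnc1 (its imidazolyl group is held only in 4)
Why: Carbonyldiimidazole activation followed by aminolysis is a standard Weinreb amide synthesis and uses no base strong enough to move the β,γ-double bond into conjugation.

Step 3
Reactants: 2 (3-bromo-4-methoxyphenoxy)(tert-butyl)dimethylsilane; 5 N-methoxy-N,4-dimethylpent-3-enamide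
Product: 8 1-[5-(tert-butyldimethylsilyloxy)-2-methoxyphenyl]-4-methylpent-3-en-1-one, via aryllithium 6 (not isolated), via lithium hemiaminal alkoxide 7 (not isolated)
Conditions: n-BuLi (1.05 equiv), THF, −78 °C; then 5 (1.2 equiv), −78 to 0 °C; aq. NH4Cl
Reagents that add atoms: n-butyllithium, CCCC[Li] (its lithium is held only in 6 and 7)
Why: Bromine–lithium exchange followed by the Weinreb ketone synthesis should stop at the chelated tetrahedral adduct, so the enolisable β,γ-unsaturated ketone is released only on quench and never meets the organolithium.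

Step 4
Reactants: 8 1-[5-(tert-butyldimethylsilyloxy)-2-methoxyphenyl]-4-methylpent-3-en-1-one
Product: 9 (1R)-1-[5-(tert-butyldimethylsilyloxy)-2-methoxyphenyl]-4-methylpent-3-en-1-ol
Conditions: RuCl(p-cymene)[(R,R)-TsDPEN] (2 mol %), HCO2H/Et3N (5:2), EtOAc, 30 °C
Reagents that add atoms: none
Why: In this Noyori asymmetric transfer hydrogenation the aryl ring is held by the CH/π contact with the cymene ligand of the (R,R)-catalyst, so hydride should go to the Si face and set C1' as R (as acetophenone gives the (R)-alcohol with this catalyst), while the isolated trisubstituted alkene is not reduced.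

Step 5
Reactants: 9 (1R)-1-[5-(tert-butyldimethylsilyloxy)-2-methoxyphenyl]-4-methylpent-3-en-1-ol; 10 3-methylbut-2-enoic acid
Product: 12 (1R)-1-[5-(tert-butyldimethylsilyloxy)-2-methoxyphenyl]-4-methylpent-3-en-1-yl 3-methylbut-2-enoate, via O-acylisourea 11 (not isolated)
Conditions: DCC (1.5 equiv), DMAP (0.2 equiv), CH2Cl2, 0 °C to rt
Reagents that add atoms: N,N'-dicyclohexylcarbodiimide, C(=NC1CCCCC1)=NC1CCCCC1 (held only in 11)
Why: Steglich esterification acylates the secondary benzylic alcohol on oxygen without breaking the C1'–O bond, so the R configuration is retained, and using the acid in place of the acid chloride with amine base avoids vinylketene formation and deconjugation of the acyl group.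

Step 6
Reactants: 12 (1R)-1-[5-(tert-butyldimethylsilyloxy)-2-methoxyphenyl]-4-methylpent-3-en-1-yl 3-methylbut-2-enoate
Product: 13 (1R)-1-(5-hydroxy-2-methoxyphenyl)-4-methylpent-3-en-1-yl 3-methylbut-2-enoate
Conditions: Bu4NF (1.1 equiv), AcOH (1.2 equiv), THF, 0 °C
Reagents that add atoms: none
Why: Fluoride-mediated desilylation cleaves an aryl silyl ether much faster than an alkyl ester, and the acetic acid buffer keeps the freed phenoxide from attacking the ester.

Step 7
Reactants: 13 (1R)-1-(5-hydroxy-2-methoxyphenyl)-4-methylpent-3-en-1-yl 3-methylbut-2-enoate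
Product: 14 (1R)-1-(6,6-dimethoxy-3-oxocyclohexa-1,4-dien-1-yl)-4-methylpent-3-en-1-yl 3-methylbut-2-enoate
Conditions: PhI(OAc)2 (1.1 equiv), MeOH, 0 °C
Reagents that add atoms: methanol, CO
Why: Hypervalent-iodine oxidative dearomatisation of a para-methoxyphenol in methanol adds methanol para to the phenol oxygen and should give the 4,4-dimethoxycyclohexadienone, which fixes the future C5 oxygen as the ketal and the future C8 oxygen as the ketone.

Step 8
Reactants: 15 succinic anhydride
Product: 17 2,5-bis(trimethylsilyloxy)furan, via 5-(trimethylsilyloxy)furan-2(3H)-one 16 (not isolated)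
Conditions: Me3SiOTf (2.2 equiv), Et3N (2.5 equiv), Et2O, 0 °C to rt; separation from the ammonium salt, bulb-to-bulb distillation
Reagents that add atoms: trimethylsilyl trifluoromethanesulfonate, C[Si](C)(C)OS(=O)(=O)C(F)(F)F
Why: Two successive O-silylations of the anhydride enolates (silyl enol ether formation) are the known way to turn a succinic anhydride into a 2,5-bis(silyloxy)furan.

Step 9
Reactants: 14 (1R)-1-(6,6-dimethoxy-3-oxocyclohexa-1,4-dien-1-yl)-4-methylpent-3-en-1-yl 3-methylbut-2-enoate; 17 2,5-bis(trimethylsilyloxy)furan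
Product: 20 8-hydroxy-5-methoxy-6-[(1R)-4-methyl-1-(3-methylbut-2-enoyloxy)pent-3-en-1-yl]naphthalene-1,4-dione, via oxa-bridged cycloadduct 18 (not isolated), via ene-trione ketal 19 (not isolated)
Conditions: 17 (3 equiv), PhMe, 80 °C, sealed tube, Ar, base-washed glassware; then SiO2, CH2Cl2, rt
Reagents that add atoms: none
Why: Proposed new method: the C4a=C8a bond of dienone 14, made electron-poor by the C8 carbonyl and the inductively withdrawing C5 ketal, should add suprafacially across C2 and C5 of the very electron-rich, weakly aromatic furan 17 in a thermal normal-demand Diels–Alder reaction that forms C1–C8a and C4–C4a and gives the oxygen-bridged bis(silyl ketal) 18; the closest known reaction types are the cycloaddition of 2,5-bis(trimethylsilyloxy)furans with quinones, which gives hydroxylated quinones after loss of hexamethyldisiloxane, and thermal Diels–Alder reactions of quinone monoketals with oxygenated dienes. Ring B closes as the six-membered ring of this intermolecular [4+2] annulation, both bonds being made in one concerted step. Collapse of the bridge in 18 with loss of (Me3Si)2O gives ene-trione 19 with C1 and C4 already at the quinone level, so no oxidant is needed; enolisation of the C8 ketone through the doubly activated C8a–H and E1cB loss of one C5 methoxy group through C4a–H (alpha to the C4 carbonyl) then aromatise ring A as the C5 methyl ether and the C8 phenol, which makes the sequence irreversible. No new stereocentre persists, since C1 and C4 become carbonyl carbons and C4a and C8a become aromatic, so facial and endo/exo selectivity do not matter, and C1' is untouched under neutral conditions. The step needs site selectivity for C4a=C8a over the C6=C7 bond, which the branched C6 substituent should secure by shielding that trisubstituted bond; the furan is symmetric, so there is no regiochemical question, and leaving out Lewis acid should suppress ionisation of the ketal and Mukaiyama–Michael attack through furan C3.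

**Compound list**

1 | 3-bromo-4-methoxyphenol | COc1ccc(O)cc1Br | starting material
2 | (3-bromo-4-methoxyphenoxy)(tert-butyl)dimethylsilane | COc1ccc(O[Si](C)(C)C(C)(C)C)cc1Br | intermediate
3 | 4-methylpent-3-enoic acid | CC(C)=CCC(O)=O | starting material
4 | 1-(imidazol-1-yl)-4-methylpent-3-en-1-one (acyl imidazole, not isolated) | CC(C)=CCC(=O)n1ccnc1 | intermediate
5 | N-methoxy-N,4-dimethylpent-3-enamide | CC(C)=CCC(=O)N(C)OC | intermediate
6 | [5-(tert-butyldimethylsilyloxy)-2-methoxyphenyl]lithium (not isolated) | [Li]c1cc(O[Si](C)(C)C(C)(C)C)ccc1OC | intermediate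
7 | lithium 1-[5-(tert-butyldimethylsilyloxy)-2-methoxyphenyl]-1-[methoxy(methyl)amino]-4-methylpent-3-en-1-olate (racemic at the carbinol carbon, not isolated) | COc1ccc(O[Si](C)(C)C(C)(C)C)cc1C([O-])(CC=C(C)C)N(C)OC.[Li+] | intermediate
8 | 1-[5-(tert-butyldimethylsilyloxy)-2-methoxyphenyl]-4-methylpent-3-en-1-one | COc1ccc(O[Si](C)(C)C(C)(C)C)cc1C(=O)CC=C(C)C | intermediate
9 | (1R)-1-[5-(tert-butyldimethylsilyloxy)-2-methoxyphenyl]-4-methylpent-3-en-1-ol | COc1ccc(O[Si](C)(C)C(C)(C)C)cc1[C@@H](CC=C(C)C)O | intermediate
10 | 3-methylbut-2-enoic acid | CC(C)=CC(O)=O | starting material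
11 | N,N'-dicyclohexyl-O-(3-methylbut-2-enoyl)isourea (not isolated) | CC(C)=CC(=O)OC(=NC1CCCCC1)NC1CCCCC1 | intermediate
12 | (1R)-1-[5-(tert-butyldimethylsilyloxy)-2-methoxyphenyl]-4-methylpent-3-en-1-yl 3-methylbut-2-enoate | COc1ccc(O[Si](C)(C)C(C)(C)C)cc1[C@@H](CC=C(C)C)OC(=O)C=C(C)C | intermediate
13 | (1R)-1-(5-hydroxy-2-methoxyphenyl)-4-methylpent-3-en-1-yl 3-methylbut-2-enoate | COc1ccc(O)cc1[C@@H](CC=C(C)C)OC(=O)C=C(C)C | intermediate
14 | (1R)-1-(6,6-dimethoxy-3-oxocyclohexa-1,4-dien-1-yl)-4-methylpent-3-en-1-yl 3-methylbut-2-enoate (ring A quinone monoketal) | O=C1C=CC(OC)(OC)C([C@@H](CC=C(C)C)OC(=O)C=C(C)C)=C1 | intermediate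
15 | succinic anhydride | O=C1CCC(=O)O1 | starting material
16 | 5-(trimethylsilyloxy)furan-2(3H)-one (not isolated) | O=C1CC=C(O[Si](C)(C)C)O1 | intermediate
17 | 2,5-bis(trimethylsilyloxy)furan | C[Si](C)(C)Oc1ccc(O[Si](C)(C)C)o1 | intermediate
18 | (1R)-1-[5,5-dimethoxy-8-oxo-1,4-bis(trimethylsilyloxy)-1,4,4a,5,8,8a-hexahydro-1,4-epoxynaphthalen-6-yl]-4-methylpent-3-en-1-yl 3-methylbut-2-enoate (cis-fused; the transient ring centres form as a mixture, are erased and are left undefined; not isolated) | O=C1C=C([C@@H](CC=C(C)C)OC(=O)C=C(C)C)C(OC)(OC)C2C1C1(O[Si](C)(C)C)C=CC2(O[Si](C)(C)C)O1 | intermediate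
19 | (1R)-1-(5,5-dimethoxy-1,4,8-trioxo-1,4,4a,5,8,8a-hexahydronaphthalen-6-yl)-4-methylpent-3-en-1-yl 3-methylbut-2-enoate (C4a and C8a transient and undefined; not isolated) | O=C1C=C([C@@H](CC=C(C)C)OC(=O)C=C(C)C)C(OC)(OC)C2C1C(=O)C=CC2=O | intermediate
20 | 8-hydroxy-5-methoxy-6-[(1R)-4-methyl-1-(3-methylbut-2-enoyloxy)pent-3-en-1-yl]naphthalene-1,4-dione | COc1c([C@@H](CC=C(C)C)OC(=O)C=C(C)C)cc(O)c2c1C(=O)C=CC2=O | target

**Step count**

Total: 9 steps. Longest linear sequence: 7 steps (steps 1, 3, 4, 5, 6, 7, 9); steps 2 and 8 make the two side components.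

**Steps most likely to fail**

1. Step 9 (proposed new method).
   - What may go wrong: the cycloaddition may be slower than thermal or hydrolytic decay of the furan, or the adduct may revert before the bridge collapses. Traces of acid may ionise the ketal, so that the furan adds in a conjugate sense through C3 and ring A rearomatises without ring B closing.
   - Fallback, known chemistry, from 14 back to 20: a thermal Diels–Alder reaction of 14 with 1,4-bis(trimethylsilyloxy)cyclohexa-1,3-diene F1 (from cyclohexane-1,4-dione, Me3SiCl, Et3N, NaI, MeCN; the conjugated isomer is the reactive one) in PhMe at 110 °C should give the bicyclo[2.2.2]octene adduct, (1R)-1-[5,5-dimethoxy-8-oxo-1,4-bis(trimethylsilyloxy)-1,4,4a,5,8,8a-hexahydro-1,4-ethanonaphthalen-6-yl]-4-methylpent-3-en-1-yl 3-methylbut-2-enoate F2, whose bridgehead silyloxy groups cannot be lost by β-elimination. Pyridinium p-toluenesulfonate in CH2Cl2 should then aromatise ring A with loss of methanol to the ethano-bridged naphthol, (1R)-1-[8-hydroxy-5-methoxy-1,4-bis(trimethylsilyloxy)-1,4-dihydro-1,4-ethanonaphthalen-6-yl]-4-methylpent-3-en-1-yl 3-methylbut-2-enoate F3. Alder–Rickert extrusion of ethene (1,2-dichlorobenzene, about 200 °C) should give (1R)-1-[4-hydroxy-1-methoxy-5,8-bis(trimethylsilyloxy)naphthalen-2-yl]-4-methylpent-3-en-1-yl 3-methylbut-2-enoate F4. Bu4NF/AcOH should free the hydroquinone, (1R)-1-(4,5,8-trihydroxy-1-methoxynaphthalen-2-yl)-4-methylpent-3-en-1-yl 3-methylbut-2-enoate F5, and Ag2O in CH2Cl2 should oxidise its ring B hydroquinone to the quinone 20.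
   - This keeps the regiochemical information of the ketal and uses known reaction types (Diels–Alder reactions of quinone monoketals with silyloxy dienes, retro-Diels–Alder loss of ethene, hydroquinone oxidation). Its cost is four operations and a hot extrusion step that the benzylic ester must survive.

2. Step 4.
   - What may go wrong: facial discrimination may erode because the ortho-methoxy group disturbs the aryl–catalyst contact, and the amine may promote migration of the C3'=C4' bond into conjugation, after which the wrong ketone is reduced.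
   - Fallback, from 2 back to 9, bypassing ketone 8: bromine–lithium exchange of 2 (n-BuLi, THF, −78 °C) and quench of aryllithium 6 with DMF should give 5-(tert-butyldimethylsilyloxy)-2-methoxybenzaldehyde F6. Brown allylboration with allyl-B(Ipc)2, generated from allylmagnesium bromide and (+)-Ipc2BOMe (the enantiomer derived from (−)-α-pinene), Et2O, −78 °C, then NaOH/H2O2, should give (1R)-1-[5-(tert-butyldimethylsilyloxy)-2-methoxyphenyl]but-3-en-1-ol F7, the sense that benzaldehyde shows with this reagent. Cross-metathesis of F7 with excess 2-methylbut-2-ene and the second-generation Grubbs catalyst RuCl2(=CHPh)(PCy3)(H2IMes) in CH2Cl2 at 40 °C should install the trisubstituted alkene and return 9.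

3. Step 3.
   - What may go wrong: proton transfer from the doubly activated α-CH2 of amide 5 to aryllithium 6 (enolisation in place of addition) would return protonated arene and unchanged amide.
   - Fallback, from 2 and 3 back to 8: acid 3 with oxalyl chloride and catalytic DMF in CH2Cl2 should give 4-methylpent-3-enoyl chloride F8. Aryllithium 6 from 2 is transmetalated with ZnCl2 (THF, −78 °C to 0 °C) to the much less basic [5-(tert-butyldimethylsilyloxy)-2-methoxyphenyl]zinc chloride F9. Negishi acylation of F9 with F8, catalysed by Pd(PPh3)4 in THF at 0 °C to rt, should give ketone 8 without a strongly basic organometallic ever meeting an enolisable acyl partner.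

**Further compounds**

F1 | step 9 | 1,4-bis(trimethylsilyloxy)cyclohexa-1,3-diene | C[Si](C)(C)OC1=CC=C(O[Si](C)(C)C)CC1
F2 | step 9 | (1R)-1-[5,5-dimethoxy-8-oxo-1,4-bis(trimethylsilyloxy)-1,4,4a,5,8,8a-hexahydro-1,4-ethanonaphthalen-6-yl]-4-methylpent-3-en-1-yl 3-methylbut-2-enoate | O=C1C=C([C@@H](CC=C(C)C)OC(=O)C=C(C)C)C(OC)(OC)C2C1C1(O[Si](C)(C)C)C=CC2(O[Si](C)(C)C)CC1
F3 | step 9 | (1R)-1-[8-hydroxy-5-methoxy-1,4-bis(trimethylsilyloxy)-1,4-dihydro-1,4-ethanonaphthalen-6-yl]-4-methylpent-3-en-1-yl 3-methylbut-2-enoate | COc1c([C@@H](CC=C(C)C)OC(=O)C=C(C)C)cc(O)c2c1C1(O[Si](C)(C)C)C=CC2(O[Si](C)(C)C)CC1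
F4 | step 9 | (1R)-1-[4-hydroxy-1-methoxy-5,8-bis(trimethylsilyloxy)naphthalen-2-yl]-4-methylpent-3-en-1-yl 3-methylbut-2-enoate | COc1c([C@@H](CC=C(C)C)OC(=O)C=C(C)C)cc(O)c2c(O[Si](C)(C)C)ccc(O[Si](C)(C)C)c12
F5 | step 9 | (1R)-1-(4,5,8-trihydroxy-1-methoxynaphthalen-2-yl)-4-methylpent-3-en-1-yl 3-methylbut-2-enoate | COc1c([C@@H](CC=C(C)C)OC(=O)C=C(C)C)cc(O)c2c(O)ccc(O)c12
F6 | step 4 | 5-(tert-butyldimethylsilyloxy)-2-methoxybenzaldehyde | COc1ccc(O[Si](C)(C)C(C)(C)C)cc1C=O
F7 | step 4 | (1R)-1-[5-(tert-butyldimethylsilyloxy)-2-methoxyphenyl]but-3-en-1-ol | COc1ccc(O[Si](C)(C)C(C)(C)C)cc1[C@@H](CC=C)O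
F8 | step 3 | 4-methylpent-3-enoyl chloride | CC(C)=CCC(Cl)=O
F9 | step 3 | [5-(tert-butyldimethylsilyloxy)-2-methoxyphenyl]zinc chloride | Cl[Zn]c1cc(O[Si](C)(C)C(C)(C)C)ccc1OC
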